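**Retrosynthetic overview**

- The strategy rests on the central benzene ring: C1 carries the CH2CH2(3-hydroxyphenyl) chain, C2 the 4-hydroxybenzyl CH2, and C3 and C5 the methoxy groups. This is the oxygen pattern of an orsellinate-type resorcylate, with the phenethyl group as the chain starter on C1 and the benzylic carbon on C2 in the place of the carboxyl carbon.
- The bond from the C2 benzylic carbon to the 4-hydroxyphenyl ring is made by an aryllithium opening a benzodioxinone (salicylate acetonide) to a benzophenone; the C=O is later reduced to CH2.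
- The benzene ring of that benzodioxinone is disconnected at C1–C2 by a retro-aldol/retro-dehydration to a diketo dioxinone, which is a masked 3,5,7-triketo acid.
- The diketo dioxinone comes from the dianion of a keto dioxinone and the Weinreb amide of 3-(3-benzyloxyphenyl)propanoic acid; the keto dioxinone comes from trimethyldioxinone and acetyl chloride.
- Ring order: the dioxinone ring and both outer benzene rings are bought; the central benzene ring is the only ring formed, in step 5.

Key step: step 5

Remark on the chemistry: the target has no stereocentre. The one stereocentre of transient 7 forms racemic and is destroyed in the same step, so its SMILES carries no configuration.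

**Route**

Step 1
Reactants: 1 3-(3-hydroxyphenyl)propanoic acid
Product: 2 benzyl 3-(3-benzyloxyphenyl)propanoate
Conditions: BnBr (2.3 equiv), K2CO3 (3 equiv), DMF, 60 °C
Reagents that add atoms: benzyl bromide, BrCc1ccccc1
Why: Williamson etherification of the phenoxide and SN2 esterification of the carboxylate run side by side under carbonate base, so both acidic OH groups are capped in one operation.

Step 2
Reactants: 2 benzyl 3-(3-benzyloxyphenyl)propanoate
Product: 3 3-(3-benzyloxyphenyl)-N-methoxy-N-methylpropanamide
Conditions: MeNHOMe·HCl (1.5 equiv), i-PrMgCl (3.0 equiv), THF, −20 → 0 °C; aq. NH4Cl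
Reagents that add atoms: N,O-dimethylhydroxylamine hydrochloride, CNOC.Cl
Why: The chloromagnesium amide of N,O-dimethylhydroxylamine, formed in the flask, converts the ester directly into the Weinreb amide by aminolysis, and the aryl benzyl ether is inert to it.

Step 3
Reactants: 4 2,2,6-trimethyl-4H-1,3-dioxin-4-one
Product: 5 2,2-dimethyl-6-(2-oxopropyl)-4H-1,3-dioxin-4-one
Conditions: LiN(SiMe3)2 (1.0 equiv relative to 4), THF, −78 °C; AcCl (0.5 equiv), −78 °C; aq. NH4Cl
Reagents that add atoms: acetyl chloride, CC(Cl)=O
Why: Gamma-deprotonation gives the lithium dienolate, which is C-acylated at the exocyclic carbon by acetyl chloride in a vinylogous Claisen-type acylation, the second equivalent of dienolate taking up the acidic proton of the product.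

Step 4
Reactants: 5 2,2-dimethyl-6-(2-oxopropyl)-4H-1,3-dioxin-4-one; 3 3-(3-benzyloxyphenyl)-N-methoxy-N-methylpropanamide
Product: 6 6-[6-(3-benzyloxyphenyl)-2,4-dioxohexyl]-2,2-dimethyl-4H-1,3-dioxin-4-one
Conditions: LiN(i-Pr)2 (2.1 equiv relative to 5), THF, −78 → −40 °C; then 3, −78 → −20 °C; aq. NH4Cl; used crude
Reagents that add atoms: none
Why: Double deprotonation of 5 gives an acetoacetate-type dianion whose more reactive methyl-derived carbanion attacks the Weinreb amide in a crossed Claisen condensation, the chelated tetrahedral adduct holding back over-addition until the quench.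

Step 5
Reactants: 6 6-[6-(3-benzyloxyphenyl)-2,4-dioxohexyl]-2,2-dimethyl-4H-1,3-dioxin-4-one
Product: 8 5-[2-(3-benzyloxyphenyl)ethyl]-7-hydroxy-2,2-dimethyl-4H-1,3-benzodioxin-4-one, via racemic aldol adduct 7 (not isolated)
Conditions: K2CO3 (2 equiv), i-PrOH/CH2Cl2, rt; then HCl in MeOH, rt
Reagents that add atoms: none
Why: K2CO3 removes the doubly activated proton between the dioxinone and the adjacent ketone, and the extended enolate attacks through the dioxinone alkene carbon (future C2) on the chain-end ketone (future C1) to give aldol adduct 7; HCl then dehydrates 7 and the remaining ring ketone enolizes, so the benzene ring appears fused to the intact dioxinone. The closest known reaction type is the base-then-acid aldol cyclization–aromatization of diketo dioxinones to acetonide-protected resorcylates, itself modelled on orsellinate biosynthesis. The one ring formed, the central carbocycle, closes in a six-membered 6-(enolexo)-exo-trig aldol mode. The only new stereocentre, the carbinol carbon of 7, forms racemic and is erased by the dehydration, so no element of control is required. The step needs C–C aldol closure to win over Claisen-type attack on the carboxyl terminus and over O-cyclization to a pyranone; the dioxinone secures this because it holds the carboxyl carbon as a cyclic enol-ester acetal that is no acceptor here and makes its alkene carbon the only carbon nucleophile placed six atoms from a ketone, while running the base stage first forms the C–C bond before any acid-promoted oxygen closure can set in.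

Step 6
Reactants: 8 5-[2-(3-benzyloxyphenyl)ethyl]-7-hydroxy-2,2-dimethyl-4H-1,3-benzodioxin-4-one
Product: 9 5-[2-(3-benzyloxyphenyl)ethyl]-7-methoxy-2,2-dimethyl-4H-1,3-benzodioxin-4-one
Conditions: MeI, K2CO3, acetone, reflux
Reagents that add atoms: iodomethane, CI
Why: Williamson O-methylation of the only free phenol, the dioxinone carbonyl being inert to carbonate and iodomethane.

Step 7
Reactants: 9 5-[2-(3-benzyloxyphenyl)ethyl]-7-methoxy-2,2-dimethyl-4H-1,3-benzodioxin-4-one; 10 1-(benzyloxy)-4-bromobenzene
Product: 12 (4-benzyloxyphenyl){2-[2-(3-benzyloxyphenyl)ethyl]-6-hydroxy-4-methoxyphenyl}methanone, via 4-benzyloxyphenyllithium 11 (not isolated)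
Conditions: 10 (2.5 equiv), n-BuLi (2.5 equiv), THF, −78 °C; then 9, −78 → 0 °C; aq. NH4Cl
Reagents that add atoms: none
Why: Bromine–lithium exchange gives 11, which adds to the lactone-type carbonyl in a nucleophilic acyl substitution; the adduct collapses with loss of acetone to the lithium phenoxide of the ortho-hydroxy ketone, which is too electron-rich and hindered to take a second aryllithium, and the excess of 11 covers what the released acetone consumes.

Step 8
Reactants: 12 (4-benzyloxyphenyl){2-[2-(3-benzyloxyphenyl)ethyl]-6-hydroxy-4-methoxyphenyl}methanone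
Product: 13 (4-benzyloxyphenyl){2-[2-(3-benzyloxyphenyl)ethyl]-4,6-dimethoxyphenyl}methanone
Conditions: MeI, K2CO3, DMF, 50 °C
Reagents that add atoms: iodomethane, CI
Why: Williamson methylation of the hydrogen-bonded ortho-hydroxy ketone needs the polar solvent and gentle warming but has no competing nucleophilic site.

Step 9
Reactants: 13 (4-benzyloxyphenyl){2-[2-(3-benzyloxyphenyl)ethyl]-4,6-dimethoxyphenyl}methanone
Product: 14 1-[2-(3-benzyloxyphenyl)ethyl]-2-(4-benzyloxybenzyl)-3,5-dimethoxybenzene
Conditions: Et3SiH (4 equiv), CF3CO2H/CH2Cl2, 0 °C → rt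
Reagents that add atoms: none
Why: Ionic hydrogenation of a diaryl ketone: protonation and hydride transfer give the carbinol, which ionizes to a doubly aryl-stabilized cation that takes a second hydride from the excess silane faster than it can be captured by an arene, and aryl benzyl ethers tolerate CF3CO2H at this temperature.

Step 10
Reactants: 14 1-[2-(3-benzyloxyphenyl)ethyl]-2-(4-benzyloxybenzyl)-3,5-dimethoxybenzene
Product: 15 gymconopin D, 3-{2-[2-(4-hydroxybenzyl)-3,5-dimethoxyphenyl]ethyl}phenol
Conditions: H2 (1 atm), Pd/C (10%), EtOAc/MeOH, rt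
Reagents that add atoms: none
Why: Catalytic hydrogenolysis cleaves both aryl benzyl ethers, while the methyl ethers, the diarylmethane and the bibenzyl unit are not touched.

**Compound list**

1 | 3-(3-hydroxyphenyl)propanoic acid | OC(=O)CCc1cccc(O)c1 | starting material
2 | benzyl 3-(3-benzyloxyphenyl)propanoate | O=C(CCc1cccc(OCc2ccccc2)c1)OCc1ccccc1 | intermediate
3 | 3-(3-benzyloxyphenyl)-N-methoxy-N-methylpropanamide | CON(C)C(=O)CCc1cccc(OCc2ccccc2)c1 | intermediate
4 | 2,2,6-trimethyl-4H-1,3-dioxin-4-one | CC1=CC(=O)OC(C)(C)O1 | starting material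
5 | 2,2-dimethyl-6-(2-oxopropyl)-4H-1,3-dioxin-4-one | CC(=O)CC1=CC(=O)OC(C)(C)O1 | intermediate
6 | 6-[6-(3-benzyloxyphenyl)-2,4-dioxohexyl]-2,2-dimethyl-4H-1,3-dioxin-4-one | CC1(C)OC(=O)C=C(CC(=O)CC(=O)CCc2cccc(OCc3ccccc3)c2)O1 | intermediate
7 | racemic aldol adduct, 5-[2-(3-benzyloxyphenyl)ethyl]-5-hydroxy-2,2-dimethyl-5,6-dihydro-4H-1,3-benzodioxine-4,7(8H)-dione | CC1(C)OC(=O)C2=C(CC(=O)CC2(O)CCc2cccc(OCc3ccccc3)c2)O1 | intermediate (not isolated)
8 | 5-[2-(3-benzyloxyphenyl)ethyl]-7-hydroxy-2,2-dimethyl-4H-1,3-benzodioxin-4-one | CC1(C)OC(=O)c2c(CCc3cccc(OCc4ccccc4)c3)cc(O)cc2O1 | intermediate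
9 | 5-[2-(3-benzyloxyphenyl)ethyl]-7-methoxy-2,2-dimethyl-4H-1,3-benzodioxin-4-one | COc1cc(CCc2cccc(OCc3ccccc3)c2)c2c(c1)OC(C)(C)OC2=O | intermediate
10 | 1-(benzyloxy)-4-bromobenzene | Brc1ccc(OCc2ccccc2)cc1 | starting material
11 | 4-benzyloxyphenyllithium | [Li]c1ccc(OCc2ccccc2)cc1 | intermediate (not isolated)
12 | (4-benzyloxyphenyl){2-[2-(3-benzyloxyphenyl)ethyl]-6-hydroxy-4-methoxyphenyl}methanone | COc1cc(O)c(C(=O)c2ccc(OCc3ccccc3)cc2)c(CCc2cccc(OCc3ccccc3)c2)c1 | intermediate
13 | (4-benzyloxyphenyl){2-[2-(3-benzyloxyphenyl)ethyl]-4,6-dimethoxyphenyl}methanone | COc1cc(OC)c(C(=O)c2ccc(OCc3ccccc3)cc2)c(CCc2cccc(OCc3ccccc3)c2)c1 | intermediate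
14 | 1-[2-(3-benzyloxyphenyl)ethyl]-2-(4-benzyloxybenzyl)-3,5-dimethoxybenzene | COc1cc(OC)c(Cc2ccc(OCc3ccccc3)cc2)c(CCc2cccc(OCc3ccccc3)c2)c1 | intermediate
15 | gymconopin D, 3-{2-[2-(4-hydroxybenzyl)-3,5-dimethoxyphenyl]ethyl}phenol | COc1cc(CCc2cccc(O)c2)c(Cc2ccc(O)cc2)c(OC)c1 | target

**Step count**

Total steps: 10. Longest linear sequence: 9 steps (steps 1, 2, 4, 5, 6, 7, 8, 9, 10, from compound 1).

**Steps most likely to fail**

Step 5 (key step). The extended enolate may close through oxygen or be cut by retro-Claisen cleavage instead of forming the C–C bond, or the aldol adduct may lose its acetonide before it dehydrates, so that the ring does not aromatize. The fallback sets out from 3 and comes back at 8; it builds the ring by a classical Michael–Claisen annulation and oxidative aromatization instead of by folding. Compound 3 is reduced with i-Bu2AlH (THF, −78 °C) to 3-(3-benzyloxyphenyl)propanal F1. A Wittig reaction with 1-(triphenylphosphoranylidene)propan-2-one (toluene, 80 °C) should give (E)-6-(3-benzyloxyphenyl)hex-3-en-2-one F2. Dimethyl malonate and NaOMe in MeOH at reflux add in a Michael sense and close the ring by intramolecular Claisen condensation to racemic methyl 6-[2-(3-benzyloxyphenyl)ethyl]-4-hydroxy-2-oxocyclohex-3-ene-1-carboxylate F3. Bromination–dehydrobromination (Br2, DMF, 0 → 80 °C) aromatizes it to methyl 6-[2-(3-benzyloxyphenyl)ethyl]-2,4-dihydroxybenzoate F4. Saponification (aq. KOH, MeOH, reflux; cold acidification) gives 6-[2-(3-benzyloxyphenyl)ethyl]-2,4-dihydroxybenzoic acid F5, and acetone with (CF3CO)2O and CF3CO2H (0 °C → rt) closes the acetonide to give 8.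

Step 7. The aryllithium may act as a base (lithiation of the benzylic CH2 ortho to the lactone carbonyl), may be used up by the acetone that the collapsing adduct releases, or may add a second time to the freed ketone. The fallback sets out from 9 and 10 and comes back at 14; the aryl group is added to an aldehyde instead of to the lactone, so steps 8 and 9 are not needed. Compound 9 is reduced with i-Bu2AlH (CH2Cl2, −78 °C); the lactol acetal collapses on work-up with loss of acetone to 2-[2-(3-benzyloxyphenyl)ethyl]-6-hydroxy-4-methoxybenzaldehyde F6. Methylation (MeI, K2CO3, DMF) gives 2-[2-(3-benzyloxyphenyl)ethyl]-4,6-dimethoxybenzaldehyde F7. Aryllithium 11 (from 10 and n-BuLi, THF, −78 °C) adds to the aldehyde to give racemic (4-benzyloxyphenyl){2-[2-(3-benzyloxyphenyl)ethyl]-4,6-dimethoxyphenyl}methanol F8. This carbinol ionizes far more easily than ketone 13, so Et3SiH/CF3CO2H (CH2Cl2, −20 °C) should take it to 14.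

Step 9. The hindered, electron-rich ketone may accept the first hydride slowly, and on longer exposure to acid the diarylmethyl cation may be captured by the benzyloxyphenyl ring of the phenethyl arm (Friedel–Crafts closure of a seven-membered ring) or the aryl benzyl ethers may be cleaved. The fallback sets out from 12 and comes back at 14; it removes the carbonyl oxygen before the second methylation, through an ortho-quinone methide under basic hydride conditions, so no carbocation is formed. Compound 12 is acylated with ethyl chloroformate and Et3N (THF, 0 °C) to 2-(4-benzyloxybenzoyl)-3-[2-(3-benzyloxyphenyl)ethyl]-5-methoxyphenyl ethyl carbonate F9. NaBH4 (aq. THF, 0 °C → rt) reduces the ketone, the carbonate shifts to the new alkoxide and is expelled by the phenoxide, and the ortho-quinone methide takes a second hydride to give 2-(4-benzyloxybenzyl)-3-[2-(3-benzyloxyphenyl)ethyl]-5-methoxyphenol F10. MeI and K2CO3 (acetone, reflux) then give 14.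

**Further compounds**

F1 | step 5 | 3-(3-benzyloxyphenyl)propanal | O=CCCc1cccc(OCc2ccccc2)c1
F2 | step 5 | (E)-6-(3-benzyloxyphenyl)hex-3-en-2-one | CC(=O)/C=C/CCc1cccc(OCc2ccccc2)c1
F3 | step 5 | racemic methyl 6-[2-(3-benzyloxyphenyl)ethyl]-4-hydroxy-2-oxocyclohex-3-ene-1-carboxylate (mixture of diastereomers) | COC(=O)C1C(CCc2cccc(OCc3ccccc3)c2)CC(O)=CC1=O
F4 | step 5 | methyl 6-[2-(3-benzyloxyphenyl)ethyl]-2,4-dihydroxybenzoate | COC(=O)c1c(O)cc(O)cc1CCc1cccc(OCc2ccccc2)c1
F5 | step 5 | 6-[2-(3-benzyloxyphenyl)ethyl]-2,4-dihydroxybenzoic acid | OC(=O)c1c(O)cc(O)cc1CCc1cccc(OCc2ccccc2)c1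
F6 | step 7 | 2-[2-(3-benzyloxyphenyl)ethyl]-6-hydroxy-4-methoxybenzaldehyde | COc1cc(O)c(C=O)c(CCc2cccc(OCc3ccccc3)c2)c1
F7 | step 7 | 2-[2-(3-benzyloxyphenyl)ethyl]-4,6-dimethoxybenzaldehyde | COc1cc(OC)c(C=O)c(CCc2cccc(OCc3ccccc3)c2)c1
F8 | step 7 | racemic (4-benzyloxyphenyl){2-[2-(3-benzyloxyphenyl)ethyl]-4,6-dimethoxyphenyl}methanol | COc1cc(OC)c(C(O)c2ccc(OCc3ccccc3)cc2)c(CCc2cccc(OCc3ccccc3)c2)c1
F9 | step 9 | 2-(4-benzyloxybenzoyl)-3-[2-(3-benzyloxyphenyl)ethyl]-5-methoxyphenyl ethyl carbonate | CCOC(=O)Oc1cc(OC)cc(CCc2cccc(OCc3ccccc3)c2)c1C(=O)c1ccc(OCc2ccccc2)cc1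
F10 | step 9 | 2-(4-benzyloxybenzyl)-3-[2-(3-benzyloxyphenyl)ethyl]-5-methoxyphenol | COc1cc(O)c(Cc2ccc(OCc3ccccc3)cc2)c(CCc2cccc(OCc3ccccc3)c2)c1
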